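Numbering and enabling feature: ring A = C1, C2, C3 (ketone), C4 (CH with the acid chain), C5, C10. Ring B = C5 (C–CH3), C6, C7, C8 (CH–CH3), C9 (CH3 and benzylic C11), C10 (CH). In ring B the C8 and C9 methyls are trans-diaxial with C11 equatorial, rings A and B are trans-fused at C5–C10, and C3(=O)–C4 is the remnant of a β-keto ester. This is the imprint of two anti additions across (E)-C8=C9 and (E)-C5=C10 that begin with H+ at C8 and end at an enol carbon C4.
Cuts: hydroquinone ⇒ quinone ⇒ dimethyl ether. Next the bond from C4 to the chain CH2 (acrylate), once an ester is put back on C4. Then C4–C5 and C9–C10 in one stroke, which opens rings A and B to acyclic keto ester 18. An allyl ester is chosen so that it and the acrylate ester leave together under neutral palladium catalysis.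
Chain cuts in 18: C1–C2 (acetoacetate dianion), C10–C1 and C5–CH3 (methylalumination of an alkyne, then formaldehyde), C6–C7 (propargyl anion), aryl–C11 (aryl Grignard reagent on the (E)-1,4-dibromide of 2,3-dimethylbutadiene).
Forward: the chain grows from the arene towards the keto ester (steps 1–8). Step 9 closes ring B and then ring A in one operation. Steps 10–13 add the acid chain, remove the C4 ester and unmask the hydroquinone.
Stereochemistry: the C8=C9 geometry comes from the crystalline (E)-dibromide and the C5=C10 geometry from syn carboalumination. The absolute configuration comes from a chiral proton source acting at C8. C9, C10 and C5 are relayed by the two alkene geometries in a chair–chair fold. C4 is fixed last, by axial protonation and enolisation to the equatorial chain.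

Key step: step 9

Assumption: the direction of asymmetric induction by the SnCl4–BINOL ether acid at a tetrasubstituted alkene is unknown; the ligand is used as the enantiomer that favours the drawn decalin.
Assumption: 2-benzyloxy-2'-hydroxy-1,1'-binaphthyl is taken as a purchasable reagent (otherwise one O-benzylation of BINOL) that is recovered unchanged after step 9.

Step 1
Reactants: 1 4-methoxy-2-methylphenol
Product: 2 2-bromo-4-methoxy-6-methylphenol
Conditions: NBS (1.0 equiv), MeCN, 0 °C
Reagents that add atoms: N-bromosuccinimide, O=C1CCC(=O)N1Br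
Why: Electrophilic aromatic bromination, in which the free OH is the strongest director and its para position is blocked, so bromine should enter the single open ortho position.

Step 2
Reactants: 2 2-bromo-4-methoxy-6-methylphenol
Product: 3 1-bromo-2,5-dimethoxy-3-methylbenzene
Conditions: MeI, K2CO3, acetone, reflux
Reagents that add atoms: iodomethane, CI
Why: Williamson ether synthesis on the phenoxide, to which the aryl bromide is inert.

Step 3
Reactants: 4 2,3-dimethylbuta-1,3-diene
Product: 5 (E)-1,4-dibromo-2,3-dimethylbut-2-ene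
Conditions: Br2 (1.0 equiv), CH2Cl2, −20 °C; recrystallisation from hexane
Reagents that add atoms: bromine, BrBr
Why: Conjugate 1,4-addition of bromine to the diene gives the tetrasubstituted alkene, and recrystallisation of the solid (E)-isomer removes the (Z)-isomer and the 1,2-adduct, which fixes the later C8=C9 geometry.

Step 4
Reactants: 3 1-bromo-2,5-dimethoxy-3-methylbenzene; 5 (E)-1,4-dibromo-2,3-dimethylbut-2-ene
Product: 7 1-[(2E)-4-bromo-2,3-dimethylbut-2-en-1-yl]-2,5-dimethoxy-3-methylbenzene, via aryl Grignard reagent 6 (not isolated)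
Conditions: 3, Mg, THF, reflux; then slow addition to 5 (3 equiv), Li2CuCl4 (5 mol %), THF, −40 → 0 °C
Reagents that add atoms: none
Why: Kochi-type Li2CuCl4-catalysed coupling of a Grignard reagent with an allylic bromide, in which inverse addition to excess 5 favours single substitution and direct SN2 displacement is expected because the SN2' site is a fully substituted alkene carbon, so the (E)-geometry is kept.

Step 5
Reactants: 7 1-[(2E)-4-bromo-2,3-dimethylbut-2-en-1-yl]-2,5-dimethoxy-3-methylbenzene; 8 1-(trimethylsilyl)propyne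
Product: 11 1-[(2E)-2,3-dimethylhept-2-en-6-yn-1-yl]-2,5-dimethoxy-3-methylbenzene, via lithiated silylpropyne 9 (not isolated), via silylated enyne 10 (not isolated)
Conditions: 8, n-BuLi, THF, −78 → −20 °C; 7, −78 °C → rt; then MeOH, K2CO3 (cat.), rt
Reagents that add atoms: none
Why: SN2 alkylation of a silyl-blocked propargyllithium at the primary allylic bromide forms C6–C7 without touching the alkene, the silyl group suppresses allene formation, and base-catalysed methanolysis of the C–Si bond in the same flask frees the terminal alkyne.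

Step 6
Reactants: 11 1-[(2E)-2,3-dimethylhept-2-en-6-yn-1-yl]-2,5-dimethoxy-3-methylbenzene
Product: 14 (2E,6E)-8-(2,5-dimethoxy-3-methylphenyl)-3,6,7-trimethylocta-2,6-dien-1-ol, via alkenyl dimethylalane 12 (not isolated), via lithium alkenyl aluminate 13 (not isolated)
Conditions: Me3Al (3 equiv), Cp2ZrCl2 (0.25 equiv), CH2Cl2, 0 °C → rt; excess Me3Al and solvent evaporated; hexane–THF, n-BuLi, −78 → 0 °C; (CH2O)n, rt; aqueous work-up
Reagents that add atoms: trimethylaluminium, C[Al](C)C; paraformaldehyde (as formaldehyde), C=O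
Why: Negishi zirconium-catalysed methylalumination is a syn addition that puts CH3 on the internal carbon (C5) and aluminium on C10, and the derived aluminate takes up formaldehyde with retention, so the C5=C10 alkene is formed as the (E)-isomer.

Step 7
Reactants: 14 (2E,6E)-8-(2,5-dimethoxy-3-methylphenyl)-3,6,7-trimethylocta-2,6-dien-1-ol
Product: 15 1-[(2E,6E)-8-bromo-2,3,6-trimethylocta-2,6-dien-1-yl]-2,5-dimethoxy-3-methylbenzene
Conditions: CBr4, PPh3, CH2Cl2, 0 °C
Reagents that add atoms: tetrabromomethane, BrC(Br)(Br)Br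
Why: The Appel reaction converts the primary allylic alcohol by SN2 at C1 under neutral conditions, without allylic transposition or alkene isomerisation.

Step 8
Reactants: 15 1-[(2E,6E)-8-bromo-2,3,6-trimethylocta-2,6-dien-1-yl]-2,5-dimethoxy-3-methylbenzene; 16 allyl acetoacetate
Product: 18 allyl (6E,10E)-12-(2,5-dimethoxy-3-methylphenyl)-7,10,11-trimethyl-3-oxododeca-6,10-dienoate, via sodium lithium dianion 17 (not isolated)
Conditions: 16, NaH, THF, 0 °C; n-BuLi, 0 °C; 15, 0 °C → rt; aqueous quench
Reagents that add atoms: none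
Why: Weiler dianion alkylation, in which the more basic terminal carbanion of the acetoacetate dianion attacks the primary allylic bromide by SN2, forming C1–C2 and leaving both alkene geometries intact.

Step 9
Reactants: 18 allyl (6E,10E)-12-(2,5-dimethoxy-3-methylphenyl)-7,10,11-trimethyl-3-oxododeca-6,10-dienoate
Product: 19 allyl (4S,5R,8S,9S,10R)-9-(2,5-dimethoxy-3-methylbenzyl)-5,8,9-trimethyl-3-oxo-trans-decalin-4-carboxylate (plan numbering; C5-, C8- and C9-CH3 axial; C11 and the ester equatorial)
Conditions: SnCl4 (3.0 equiv, one of them allowed for the keto ester), 2-benzyloxy-2'-hydroxy-1,1'-binaphthyl (2.2 equiv, enantiomer chosen for the configuration of 19), toluene, −78 °C; aq. NaHCO3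
Reagents that add atoms: none
Why: Proposed new method: the naphthol O–H of the ligand, acidified by SnCl4, should hand its proton to C8 of the tetrasubstituted alkene while the C10=C5 π bond attacks C9 on the opposite face, and the tertiary C5 cation is then taken by C4 of the tin-coordinated enol of the keto ester, whose own proton is released, so the step is a net isomerisation of 18. The closest known reaction types are the SnCl4-promoted bicyclisation of dienyl β-keto esters to trans-decalin keto esters, the enantioselective proton-initiated polyene cyclisation with SnCl4–BINOL ether acids (both shown only from trisubstituted alkenes) and the acid cyclisation of pseudoirones, which does start at a tetrasubstituted alkene. Ring B closes 6-endo-trig through C9–C10 and ring A closes 6-endo-trig (enol-endo) through C4–C5, each in a chair fold. C8 is set by the alkene face that the chiral acid protonates; C9 follows from anti addition of H and C10 across the (E)-C8=C9 bond, which leaves the new C8–H equatorial, the C8 and C9 methyls trans-diaxial and C11 equatorial; C10 and C5 follow from anti addition of C9 and C4 across the (E)-C5=C10 bond (trans fusion); C4 settles by enolisation with its ester equatorial. The step needs protonation at C8 rather than at C9 or C10, C- rather than O-capture at C5 and no interference by the arene: the tetrasubstituted alkene is the most basic π bond, a C8 cation has no unstrained ring closure open to it and reverts, an O-captured tertiary enol ether is re-ionised by SnCl4, the equatorial arylmethyl group cannot reach the axial lobe at C5, and the methyl ethers keep the ortho oxygen from trapping C9 for good. Toluene at −78 °C is chosen because a free C9 cation is costly there, so proton transfer and C9–C10 bonding should stay coupled, on which the trans C8/C9 relationship depends.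

Step 10
Reactants: 19 allyl (4S,5R,8S,9S,10R)-9-(2,5-dimethoxy-3-methylbenzyl)-5,8,9-trimethyl-3-oxo-trans-decalin-4-carboxylate; 20 allyl acrylate
Product: 21 allyl (4S,5R,8S,9S,10R)-4-[3-(allyloxy)-3-oxopropyl]-9-(2,5-dimethoxy-3-methylbenzyl)-5,8,9-trimethyl-3-oxo-trans-decalin-4-carboxylate
Conditions: 20 (3 equiv), Cs2CO3 (0.3 equiv), MeCN, rt → 40 °C
Reagents that add atoms: none
Why: Base-catalysed Michael addition of a cyclic β-keto ester, in which the acrylate should approach the C3–C4 enolate axially on the face opposite the axial C5 methyl, the configuration of this quaternary C4 being erased in the next step in any case.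

Step 11
Reactants: 21 allyl (4S,5R,8S,9S,10R)-4-[3-(allyloxy)-3-oxopropyl]-9-(2,5-dimethoxy-3-methylbenzyl)-5,8,9-trimethyl-3-oxo-trans-decalin-4-carboxylate
Product: 23 3-[(4S,5R,8S,9S,10R)-9-(2,5-dimethoxy-3-methylbenzyl)-5,8,9-trimethyl-3-oxo-trans-decalin-4-yl]propanoic acid, via keto diacid 22 (not isolated)
Conditions: Pd(PPh3)4 (5 mol %), morpholine (5 equiv), THF, rt; dilute HCl work-up
Reagents that add atoms: none
Why: Tsuji–Trost allyl transfer to morpholine frees both acids at room temperature, the β-keto acid loses CO2, and the enol is protonated axially on the face anti to the C5 methyl, which places the chain equatorial, the same C4 epimer that enolisation in the amine-buffered medium favours thermodynamically.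

Step 12
Reactants: 23 3-[(4S,5R,8S,9S,10R)-9-(2,5-dimethoxy-3-methylbenzyl)-5,8,9-trimethyl-3-oxo-trans-decalin-4-yl]propanoic acid
Product: 24 3-[(4S,5R,8S,9S,10R)-5,8,9-trimethyl-9-[(5-methyl-3,6-dioxocyclohexa-1,4-dien-1-yl)methyl]-3-oxo-trans-decalin-4-yl]propanoic acid
Conditions: (NH4)2Ce(NO3)6 (2.5 equiv), MeCN–H2O, 0 °C
Reagents that add atoms: water, O
Why: Oxidative demethylation of a hydroquinone dimethyl ether to the para-quinone, a two-electron oxidation of the arene alone that leaves the ketone, the acid and all sp3 stereocentres untouched.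

Step 13
Reactants: 24 3-[(4S,5R,8S,9S,10R)-5,8,9-trimethyl-9-[(5-methyl-3,6-dioxocyclohexa-1,4-dien-1-yl)methyl]-3-oxo-trans-decalin-4-yl]propanoic acid
Product: 25 3-[(4S,5R,8S,9S,10R)-9-(2,5-dihydroxy-3-methylbenzyl)-5,8,9-trimethyl-3-oxo-trans-decalin-4-yl]propanoic acid (CNP0167047.1)
Conditions: Na2S2O4, THF–H2O, rt, argon
Reagents that add atoms: none
Why: Dithionite reduction of a quinone to its hydroquinone is fast and selective at room temperature and does not reduce the saturated ketone or disturb C4.

Compound list
1 | 4-methoxy-2-methylphenol | COc1ccc(O)c(C)c1 | starting material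
2 | 2-bromo-4-methoxy-6-methylphenol | COc1cc(C)c(O)c(Br)c1 | intermediate
3 | 1-bromo-2,5-dimethoxy-3-methylbenzene | COc1cc(C)c(OC)c(Br)c1 | intermediate
4 | 2,3-dimethylbuta-1,3-diene | C=C(C)C(C)=C | starting material
5 | (E)-1,4-dibromo-2,3-dimethylbut-2-ene | BrC/C(C)=C(C)/CBr | intermediate
6 | (2,5-dimethoxy-3-methylphenyl)magnesium bromide (not isolated) | COc1cc(C)c(OC)c([Mg]Br)c1 | intermediate
7 | 1-[(2E)-4-bromo-2,3-dimethylbut-2-en-1-yl]-2,5-dimethoxy-3-methylbenzene | COc1cc(C)c(OC)c(C/C(C)=C(C)/CBr)c1 | intermediate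
8 | 1-(trimethylsilyl)propyne | CC#C[Si](C)(C)C | starting material
9 | 3-lithio-1-(trimethylsilyl)propyne (not isolated) | [Li]CC#C[Si](C)(C)C | intermediate
10 | [(5E)-7-(2,5-dimethoxy-3-methylphenyl)-5,6-dimethylhept-5-en-1-yn-1-yl]trimethylsilane (not isolated) | C[Si](C)(C)C#CCC/C(C)=C(C)/Cc1cc(OC)cc(C)c1OC | intermediate
11 | 1-[(2E)-2,3-dimethylhept-2-en-6-yn-1-yl]-2,5-dimethoxy-3-methylbenzene | C#CCC/C(C)=C(C)/Cc1cc(OC)cc(C)c1OC | intermediate
12 | [(1E,5E)-7-(2,5-dimethoxy-3-methylphenyl)-2,5,6-trimethylhepta-1,5-dien-1-yl]dimethylalane (not isolated) | C[Al](C)/C=C(C)/CC/C(C)=C(C)/Cc1cc(OC)cc(C)c1OC | intermediate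
13 | lithium butyl[(1E,5E)-7-(2,5-dimethoxy-3-methylphenyl)-2,5,6-trimethylhepta-1,5-dien-1-yl]dimethylaluminate (not isolated) | [Li+].CCCC[Al-](C)(C)/C=C(C)/CC/C(C)=C(C)/Cc1cc(OC)cc(C)c1OC | intermediate
14 | (2E,6E)-8-(2,5-dimethoxy-3-methylphenyl)-3,6,7-trimethylocta-2,6-dien-1-ol | OC/C=C(C)/CC/C(C)=C(C)/Cc1cc(OC)cc(C)c1OC | intermediate
15 | 1-[(2E,6E)-8-bromo-2,3,6-trimethylocta-2,6-dien-1-yl]-2,5-dimethoxy-3-methylbenzene | BrC/C=C(C)/CC/C(C)=C(C)/Cc1cc(OC)cc(C)c1OC | intermediate
16 | allyl acetoacetate | CC(=O)CC(=O)OCC=C | starting material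
17 | sodium lithium dianion of allyl acetoacetate (not isolated) | [Na+].[Li+].C=C([O-])C=C([O-])OCC=C | intermediate
18 | allyl (6E,10E)-12-(2,5-dimethoxy-3-methylphenyl)-7,10,11-trimethyl-3-oxododeca-6,10-dienoate | C=CCOC(=O)CC(=O)CC/C=C(C)/CC/C(C)=C(C)/Cc1cc(OC)cc(C)c1OC | intermediate
19 | allyl (4S,5R,8S,9S,10R)-9-(2,5-dimethoxy-3-methylbenzyl)-5,8,9-trimethyl-3-oxo-trans-decalin-4-carboxylate | Cc1cc(OC)cc(C[C@]2(C)[C@H]3CCC(=O)[C@@H](C(=O)OCC=C)[C@]3(C)CC[C@@H]2C)c1OC | intermediate
20 | allyl acrylate | C=CC(=O)OCC=C | starting material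
21 | allyl (4S,5R,8S,9S,10R)-4-[3-(allyloxy)-3-oxopropyl]-9-(2,5-dimethoxy-3-methylbenzyl)-5,8,9-trimethyl-3-oxo-trans-decalin-4-carboxylate | Cc1cc(OC)cc(C[C@]2(C)[C@H]3CCC(=O)[C@@](CCC(=O)OCC=C)(C(=O)OCC=C)[C@]3(C)CC[C@@H]2C)c1OC | intermediate
22 | (4S,5R,8S,9S,10R)-4-(2-carboxyethyl)-9-(2,5-dimethoxy-3-methylbenzyl)-5,8,9-trimethyl-3-oxo-trans-decalin-4-carboxylic acid (not isolated) | Cc1cc(OC)cc(C[C@]2(C)[C@H]3CCC(=O)[C@@](CCC(=O)O)(C(=O)O)[C@]3(C)CC[C@@H]2C)c1OC | intermediate
23 | 3-[(4S,5R,8S,9S,10R)-9-(2,5-dimethoxy-3-methylbenzyl)-5,8,9-trimethyl-3-oxo-trans-decalin-4-yl]propanoic acid | Cc1cc(OC)cc(C[C@]2(C)[C@H]3CCC(=O)[C@@H](CCC(=O)O)[C@]3(C)CC[C@@H]2C)c1OC | intermediate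
24 | 3-[(4S,5R,8S,9S,10R)-5,8,9-trimethyl-9-[(5-methyl-3,6-dioxocyclohexa-1,4-dien-1-yl)methyl]-3-oxo-trans-decalin-4-yl]propanoic acid | CC1=CC(=O)C=C(C[C@]2(C)[C@H]3CCC(=O)[C@@H](CCC(=O)O)[C@]3(C)CC[C@@H]2C)C1=O | intermediate
25 | 3-[(4S,5R,8S,9S,10R)-9-(2,5-dihydroxy-3-methylbenzyl)-5,8,9-trimethyl-3-oxo-trans-decalin-4-yl]propanoic acid (CNP0167047.1) | Cc1cc(O)cc(C[C@]2(C)[C@H]3CCC(=O)[C@@H](CCC(=O)O)[C@]3(C)CC[C@@H]2C)c1O | target

Total step count: 13.
Longest linear sequence: 12 steps (steps 1, 2 and 4–13, from 4-methoxy-2-methylphenol); step 3 is a one-step branch.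

Steps most likely to fail

Step 9.
- Risks:
  - Weak enantiofacial discrimination in the proton transfer to a tetrasubstituted alkene.
  - Background protonation by achiral acid released when the keto ester binds SnCl4.
  - Uncoupling of protonation and ring closure, with rotation about C8–C9 that erodes the trans C8/C9 relationship.
  - Capture of the C5 cation by the enol oxygen, or proton loss after ring B alone has closed.
- Fallback: a covalent auxiliary and separation replace the chiral acid. This fallback secures enantiopurity and lets a C8 epimer be removed, but it still depends on the anti addition across C8=C9.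
  - It sets out from 18. Ester exchange with (1R,2S,5R)-menthol (DMAP, toluene, reflux, allyl alcohol distilled off) would give menthyl keto ester F1.
  - Achiral SnCl4 in CH2Cl2 (−78 → 0 °C), the established cyclisation of dienyl β-keto esters, would give two trans-decalin diastereomers: menthyl decalin ester F2, with the decalin configuration of 19, and mirror-decalin menthyl ester F3.
  - These, and any C8 epimer, are parted by crystallisation or chromatography.
  - Heating F2 with excess allyl alcohol and DMAP in toluene exchanges the ester through the acylketene and comes back to the route at 19.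

Step 4.
- Risks: halogen–metal exchange followed by 1,4-debromination of 5 back to the diene, double arylation, and some SN2' attack.
- Fallback: one terminus is masked before any organometal is present.
  - It sets out from 5. KOAc (1 equiv, DMF, rt) would give bromo acetate F4, in which neither debromination nor a second arylation is possible.
  - Li2CuCl4-catalysed coupling with Grignard reagent 6 (THF, −40 °C) gives aryl allyl acetate F5.
  - Methanolysis (K2CO3, MeOH) gives aryl allylic alcohol F6, and Appel bromination (CBr4, PPh3) comes back to the route at 7.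

Step 10.
- Risks: sluggish or reversible C–C bond formation, because a quaternary C4 must be built next to the quaternary C5, and acrylate oligomerisation taking over.
- Fallback: the quaternary centre is avoided altogether.
  - It sets out from 19. Pd(PPh3)4 (THF, rt) triggers the Tsuji decarboxylative allylation of the allyl β-keto ester itself. CO2 is lost, the C3–C4 enolate forms regiospecifically and is allylated at C4, and DBU equilibration places the new group equatorial in 4-allyl ketone F7.
  - Hydroboration (9-BBN, THF; NaOH, H2O2) gives keto alcohol F8.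
  - CrO3/H2SO4 in acetone (0 °C) oxidises the primary alcohol, and re-oxidises any C3 alcohol, to come back to the route at 23.

Further compounds
F1 | step 9 | (1R,2S,5R)-menthyl (6E,10E)-12-(2,5-dimethoxy-3-methylphenyl)-7,10,11-trimethyl-3-oxododeca-6,10-dienoate | CC(C)[C@@H]1CC[C@@H](C)C[C@H]1OC(=O)CC(=O)CC/C=C(C)/CC/C(C)=C(C)/Cc2cc(OC)cc(C)c2OC
F2 | step 9 | (1R,2S,5R)-menthyl (4S,5R,8S,9S,10R)-9-(2,5-dimethoxy-3-methylbenzyl)-5,8,9-trimethyl-3-oxo-trans-decalin-4-carboxylate | Cc1cc(OC)cc(C[C@]2(C)[C@H]3CCC(=O)[C@@H](C(=O)O[C@@H]4C[C@H](C)CC[C@H]4C(C)C)[C@]3(C)CC[C@@H]2C)c1OC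
F3 | step 9 | (1R,2S,5R)-menthyl (4R,5S,8R,9R,10S)-9-(2,5-dimethoxy-3-methylbenzyl)-5,8,9-trimethyl-3-oxo-trans-decalin-4-carboxylate | Cc1cc(OC)cc(C[C@@]2(C)[C@@H]3CCC(=O)[C@H](C(=O)O[C@@H]4C[C@H](C)CC[C@H]4C(C)C)[C@@]3(C)CC[C@H]2C)c1OC
F4 | step 4 | (2E)-4-bromo-2,3-dimethylbut-2-en-1-yl acetate | CC(=O)OC/C(C)=C(C)/CBr
F5 | step 4 | (2E)-4-(2,5-dimethoxy-3-methylphenyl)-2,3-dimethylbut-2-en-1-yl acetate | CC(=O)OC/C(C)=C(C)/Cc1cc(OC)cc(C)c1OC
F6 | step 4 | (2E)-4-(2,5-dimethoxy-3-methylphenyl)-2,3-dimethylbut-2-en-1-ol | OC/C(C)=C(C)/Cc1cc(OC)cc(C)c1OC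
F7 | step 10 | (4S,5R,8S,9S,10R)-4-allyl-9-(2,5-dimethoxy-3-methylbenzyl)-5,8,9-trimethyl-trans-decalin-3-one | Cc1cc(OC)cc(C[C@]2(C)[C@H]3CCC(=O)[C@@H](CC=C)[C@]3(C)CC[C@@H]2C)c1OC
F8 | step 10 | (4S,5R,8S,9S,10R)-9-(2,5-dimethoxy-3-methylbenzyl)-4-(3-hydroxypropyl)-5,8,9-trimethyl-trans-decalin-3-one | Cc1cc(OC)cc(C[C@]2(C)[C@H]3CCC(=O)[C@@H](CCCO)[C@]3(C)CC[C@@H]2C)c1OC
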